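The plan cuts the C4–C5 and C6–O bonds. C4, the methyl-bearing carbon at the fusion of the γ-lactone and 1,2-dioxane rings, and C6, the methyl-bearing peroxy carbon of the dioxane, are 1,3-related through the C5 methylene. C4 can therefore come from an electrophilic 5-methylfuranone carbon, C5–C6 from a 2-methylalk-1-ene and the O–O unit from hydrogen peroxide. One cationic operation joins the three and gives an open-chain tertiary hydroperoxide that still carries a butenolide; conjugate addition then closes the dioxane. The precursors are 5-methoxy-5-methylfuranone, an 11-aryl-2-methylundec-1-ene with the phenol silylated, and H2O2 delivered as its bis-silyl ether.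

Key step: step 4

Remarks on the chemistry:
- Atom labels follow the natural product: C1 lactone carbonyl, C2 its α-methylene, C3 the peroxy methine at the ring fusion, C4 the methyl-bearing lactone carbon at the ring fusion, C5 the ring methylene, C6 the methyl-bearing peroxy carbon. The target is cis-fused and (3S,4S,6R).
- Assumption: hydrogen peroxide enters the key step as its bis(trimethylsilyl) ether, made in the same flask, because a free O–H peroxide would turn Me3SiOSO2CF3 into CF3SO3H. The disconnection is unchanged.
- Compound 1 is the commercially available silyl ether of 4-bromophenol; 12 is used as its commercial urea adduct.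
- Compounds 14 and 15 are four-isomer mixtures and are written as the isomer that leads to the target; racemate 16 is written with both enantiomers in one SMILES.
- Peroxide solutions (13, 14, 15) should be kept dilute and not concentrated to dryness.

Step 1
Reactants: 1 tert-butyl(4-bromophenoxy)dimethylsilane; 2 1,8-dibromooctane
Product: 4 [4-(8-bromooctyl)phenoxy](tert-butyl)dimethylsilane, via arylmagnesium bromide 3 (not isolated)
Conditions: Mg, THF, 50 °C; then added to 2 (3 equiv), Li2CuCl4 (3 mol %), THF, 0 °C
Reagents that add atoms: none
Why: Copper-catalysed cross-coupling of an aryl Grignard reagent with a primary alkyl bromide, in which slow addition of 3 to a threefold excess of 2 should leave the second C–Br bond largely untouched; the aryl silyl ether is inert to both organometallic stages and no stereocentre is formed.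

Step 2
Reactants: 4 [4-(8-bromooctyl)phenoxy](tert-butyl)dimethylsilane; 5 3-chloro-2-methylprop-1-ene
Product: 7 tert-butyldimethyl[4-(10-methylundec-10-en-1-yl)phenoxy]silane, via alkylmagnesium bromide 6 (not isolated)
Conditions: Mg, THF, 50 °C; then 5 (1.5 equiv), CuI (5 mol %), THF, −20 to 20 °C
Reagents that add atoms: none
Why: Copper-catalysed allylic substitution of methallyl chloride by a primary alkyl Grignard reagent, in which attack at either allyl terminus gives the same 2-methylalk-1-ene, so regiochemistry is not an issue and no stereocentre is formed.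

Step 3
Reactants: 8 2-methylfuran
Product: 11 5-methoxy-5-methylfuran-2(5H)-one (racemic), via endoperoxide 9 (not isolated), via methoxy hydroperoxide 10 (not isolated)
Conditions: O2, visible light, methylene blue (C16H18ClN3S, cat.), MeOH, −78 °C; concentrate cold; then Ac2O, pyridine, CH2Cl2, 0 °C
Reagents that add atoms: dioxygen, O=O; methanol, CO
Why: Singlet-oxygen [4+2] cycloaddition to the furan gives 9, methanol opens it at the methyl-bearing acetal carbon to give 10, and acetylation–elimination of the secondary hydroperoxide (Kornblum–DeLaMare-type dehydration) forms the lactone carbonyl; the ketal stereocentre is racemic, which is immaterial because it is destroyed on ionisation.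

Step 4
Reactants: 11 5-methoxy-5-methylfuran-2(5H)-one; 7 tert-butyldimethyl[4-(10-methylundec-10-en-1-yl)phenoxy]silane; 12 hydrogen peroxide
Product: 15 (5S)-5-[(2R)-11-{4-[(tert-butyldimethylsilyl)oxy]phenyl}-2-hydroperoxy-2-methylundecyl]-5-methylfuran-2(5H)-one as part of the four-isomer mixture, via bis(trimethylsilyl) peroxide 13 (not isolated), via trimethylsilyl peroxide 14 (not isolated)
Conditions: 12·urea, (Me3SiNH)2CO, CH2Cl2, 40 °C, filter; then 7, 11 (2 equiv), Me3SiOSO2CF3 (20 mol %), CH2Cl2, −78 to −40 °C; then pyridine, MeOH, pyridinium p-toluenesulfonate (cat.), 0 °C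
Reagents that add atoms: none
Why: Proposed new method: Me3SiOSO2CF3 removes methoxide from 11 as Me3SiOMe to give an acyloxy-stabilised 5-methyl-2-oxofuranylium ion, the CH2 terminus of 7 adds to its oxygen-bearing carbon (C4–C5 bond, butenolide restored) and the tertiary C6 cation so formed is captured through oxygen by Me3SiOOSiMe3 13 (C6–O bond) with return of Me3Si+ to CF3SO3−, so that the acid turns over; 12 is silylated beforehand because a free O–H peroxide would convert Me3SiOSO2CF3 into CF3SO3H, and methanolysis of 14 finally uncovers the hydroperoxide. The closest known reaction types are Hosomi–Sakurai and Mukaiyama additions to oxocarbenium ions of 5-alkoxyfuran-2(5H)-ones, Prins-type additions of simple alkenes to oxocarbenium ions, Me3SiOSO2CF3-catalysed transfer of Me3SiOO from 13 to oxocarbenium centres and acid perhydrolysis of tertiary cations, but their union with an unactivated alkene in one flask is untested. No ring is closed in this step. Neither new stereocentre is controlled: the planar furanone cation is attacked on either face (C4) and the open-chain C6 cation is captured without bias, so all four stereoisomers are expected and the needed (4S,6R) one is selected in steps 5 and 6. The step needs Markovnikov orientation, secured by the 2-methyl group that makes only the tertiary cation accessible, attack at C4 and not at the α-carbon C2, secured by the charge residing on the oxygen-bearing carbon, and alkene-over-arene chemoselectivity, secured by the blocked para position and the bulky silyl ether beside the ortho positions. Peroxide capture must also outrun proton loss from C6, which excess 13, low temperature and a base-free medium should favour, while the reversibility of ionisation makes return of peroxide or methoxide to the furanone carbon harmless.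

Step 5
Reactants: 15 (5S)-5-[(2R)-11-{4-[(tert-butyldimethylsilyl)oxy]phenyl}-2-hydroperoxy-2-methylundecyl]-5-methylfuran-2(5H)-one (four-isomer mixture)
Product: 16 racemic cis-fused peroxylactone (1S*,4R*,6S*)-4-(9-{4-[(tert-butyldimethylsilyl)oxy]phenyl}nonyl)-4,6-dimethyl-2,3,7-trioxabicyclo[4.3.0]nonan-8-one (3S*,4S*,6R* in natural-product numbering)
Conditions: Et2NH (0.2 equiv), CF3CH2OH, 20 °C; chromatography on SiO2 to remove the C6 epimer
Reagents that add atoms: none
Why: Amine-mediated intramolecular oxa-Michael addition (6-exo-trig) of the hydroperoxide to the butenolide β-carbon, in which the short tether from C4 can reach C3 only on its own face, so the existing C4 centre sets C3 cis to the C4–C5 bond; the acidic fluoro alcohol should protonate the lactone enolate before it can attack the O–O bond, and the rigid C6-epimeric bicycles are then separated on silica.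

Step 6
Reactants: 16 racemic cis-fused peroxylactone
Product: 17 (1S,4R,6S)-4-(9-{4-[(tert-butyldimethylsilyl)oxy]phenyl}nonyl)-4,6-dimethyl-2,3,7-trioxabicyclo[4.3.0]nonan-8-one
Conditions: preparative HPLC, amylose tris(3,5-dimethylphenylcarbamate) on silica, hexane/i-PrOH, 25 °C
Reagents that add atoms: none
Why: Resolution of a racemate by preparative enantioselective chromatography, in which no bond is formed and the enantiomers differ in their transient hydrogen-bonded and π-stacked complexes with the carbamate selector; the collected fraction is to be assigned by circular dichroism against calculation and by the sign of rotation of a desilylated sample against that recorded for the natural product.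

Step 7
Reactants: 17 (1S,4R,6S)-4-(9-{4-[(tert-butyldimethylsilyl)oxy]phenyl}nonyl)-4,6-dimethyl-2,3,7-trioxabicyclo[4.3.0]nonan-8-one
Product: 18 plakortolide F
Conditions: Bu4NF, AcOH (1:1), THF, 0 °C
Reagents that add atoms: none
Why: Fluoride-induced cleavage of an aryl silyl ether, driven by the Si–F bond and the phenoxide leaving group; acetic acid buffering keeps the medium non-basic so that the β-peroxy lactone should not suffer retro-oxa-Michael opening or Kornblum–DeLaMare cleavage, and no stereocentre is touched.

Compound list
1 | tert-butyl(4-bromophenoxy)dimethylsilane | CC(C)(C)[Si](C)(C)Oc1ccc(Br)cc1 | starting material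
2 | 1,8-dibromooctane | BrCCCCCCCCBr | starting material
3 | {4-[(tert-butyldimethylsilyl)oxy]phenyl}magnesium bromide | CC(C)(C)[Si](C)(C)Oc1ccc([Mg]Br)cc1 | intermediate (not isolated)
4 | [4-(8-bromooctyl)phenoxy](tert-butyl)dimethylsilane | CC(C)(C)[Si](C)(C)Oc1ccc(CCCCCCCCBr)cc1 | intermediate
5 | 3-chloro-2-methylprop-1-ene | CC(=C)CCl | starting material
6 | (8-{4-[(tert-butyldimethylsilyl)oxy]phenyl}octyl)magnesium bromide | CC(C)(C)[Si](C)(C)Oc1ccc(CCCCCCCC[Mg]Br)cc1 | intermediate (not isolated)
7 | tert-butyldimethyl[4-(10-methylundec-10-en-1-yl)phenoxy]silane (the 11-aryl-2-methylundec-1-ene) | C=C(C)CCCCCCCCCc1ccc(O[Si](C)(C)C(C)(C)C)cc1 | intermediate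
8 | 2-methylfuran | Cc1ccco1 | starting material
9 | 1-methyl-2,3,7-trioxabicyclo[2.2.1]hept-5-ene (racemic) | CC12OOC(C=C1)O2 | intermediate (not isolated)
10 | 2-hydroperoxy-5-methoxy-5-methyl-2,5-dihydrofuran (diastereomer mixture) | COC1(C)C=CC(OO)O1 | intermediate (not isolated)
11 | 5-methoxy-5-methylfuran-2(5H)-one (racemic) | COC1(C)OC(=O)C=C1 | intermediate
12 | hydrogen peroxide (used as its urea adduct) | OO | starting material
13 | bis(trimethylsilyl) peroxide | C[Si](C)(C)OO[Si](C)(C)C | intermediate (not isolated)
14 | (5S)-5-[(2R)-11-{4-[(tert-butyldimethylsilyl)oxy]phenyl}-2-methyl-2-[(trimethylsilyl)peroxy]undecyl]-5-methylfuran-2(5H)-one (needed isomer of the four-isomer mixture) | C[C@@](OO[Si](C)(C)C)(CCCCCCCCCc1ccc(O[Si](C)(C)C(C)(C)C)cc1)C[C@]2(C)OC(=O)C=C2 | intermediate (not isolated)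
15 | (5S)-5-[(2R)-11-{4-[(tert-butyldimethylsilyl)oxy]phenyl}-2-hydroperoxy-2-methylundecyl]-5-methylfuran-2(5H)-one (needed isomer of the four-isomer mixture) | C[C@@](OO)(CCCCCCCCCc1ccc(O[Si](C)(C)C(C)(C)C)cc1)C[C@]2(C)OC(=O)C=C2 | intermediate
16 | racemic cis-fused (1S*,4R*,6S*)-4-(9-{4-[(tert-butyldimethylsilyl)oxy]phenyl}nonyl)-4,6-dimethyl-2,3,7-trioxabicyclo[4.3.0]nonan-8-one | C[C@@]1(CCCCCCCCCc2ccc(O[Si](C)(C)C(C)(C)C)cc2)C[C@]2(C)OC(=O)C[C@@H]2OO1.C[C@]1(CCCCCCCCCc2ccc(O[Si](C)(C)C(C)(C)C)cc2)C[C@@]2(C)OC(=O)C[C@H]2OO1 | intermediate
17 | (1S,4R,6S)-4-(9-{4-[(tert-butyldimethylsilyl)oxy]phenyl}nonyl)-4,6-dimethyl-2,3,7-trioxabicyclo[4.3.0]nonan-8-one (O-silyl plakortolide F) | C[C@@]1(CCCCCCCCCc2ccc(O[Si](C)(C)C(C)(C)C)cc2)C[C@]2(C)OC(=O)C[C@@H]2OO1 | intermediate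
18 | plakortolide F, (1S,4R,6S)-4-[9-(4-hydroxyphenyl)nonyl]-4,6-dimethyl-2,3,7-trioxabicyclo[4.3.0]nonan-8-one (3S,4S,6R in natural-product numbering) | C[C@@]1(CCCCCCCCCc2ccc(O)cc2)C[C@]2(C)OC(=O)C[C@@H]2OO1 | target

Total step count: 7 (steps 1–7; step 3 is a one-step branch).
Longest linear sequence: 6 steps (1 → 4 → 7 → 15 → 16 → 17 → 18).

Steps most likely to fail

Step 4 (the proposed method). The process most likely to defeat it is loss of a proton from the C6 cation before peroxide capture, or failure of an unactivated alkene to intercept the short-lived furanone cation. The fallback makes the same two bonds in separate, established operations. It sets out from 4 and comes back at 15, using 11 as before. The Grignard reagent 6 from 4 is coupled (CuI cat., THF) with commercial [2-(chloromethyl)prop-2-en-1-yl]trimethylsilane to give the allylsilane tert-butyldimethyl(4-{10-[(trimethylsilyl)methyl]undec-10-en-1-yl}phenoxy)silane F1. A Hosomi–Sakurai reaction of F1 with 11 (Me3SiOSO2CF3 cat., CH2Cl2, −78 °C) should form the C4–C5 bond with loss of silicon and give the 1,1-disubstituted alkene 5-(11-{4-[(tert-butyldimethylsilyl)oxy]phenyl}-2-methylideneundecyl)-5-methylfuran-2(5H)-one F2. Mukaiyama–Isayama hydroperoxysilylation (Co(C11H19O2)2 cat., O2, Et3SiH, ClCH2CH2Cl, 20 °C) should then place the peroxide at the tertiary carbon of the electron-rich alkene and leave the electron-poor butenolide alkene alone, giving the triethylsilyl peroxide F3. Brief methanolysis (pyridinium p-toluenesulfonate, MeOH) returns 15 as the same four-isomer mixture.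

Step 5. The ring closure itself has direct analogy; the weak point is the sorting of stereoisomers. Incomplete separation of the two C6-epimeric bicycles on silica would carry the wrong epimer into the resolution. The fallback sorts all four stereoisomers before ring closure as covalent diastereomers. It sets out from 15 and comes back at 17, so that 16 and step 6 are bypassed. Commercial (1R,2S)-trans-2-phenylcyclohexanol is acetylated (Ac2O, pyridine) to (1R,2S)-2-phenylcyclohexyl acetate F4. Methylenation with the Tebbe reagent, (C5H5)2Ti(CH2)(Cl)Al(CH3)2, gives (1R,2S)-2-phenylcyclohexyl isopropenyl ether F5. Acid-catalysed addition of the hydroperoxide mixture 15 to F5 (pyridinium p-toluenesulfonate, CH2Cl2, 0 °C) should give four diastereomeric peroxyketals that can be separated on ordinary silica. The one derived from the (5S,2'R) hydroperoxide, peroxyketal F6, is cleaved with AcOH/THF/H2O to stereochemically homogeneous 15. Under the conditions of step 5 this closes directly to 17.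

Step 1. Reaction at the second C–Br bond of the dibromide and homocoupling of the aryl Grignard reagent may erode the statistical mono-coupling. The fallback replaces the Grignard coupling by a B-alkyl Suzuki–Miyaura coupling. It sets out from 1 and comes back at 4. Commercial 8-bromooct-1-ene is hydroborated with 9-borabicyclo[3.3.1]nonane (THF, 20 °C) to 9-(8-bromooctyl)-9-borabicyclo[3.3.1]nonane F7. This is coupled in the same flask with 1 (PdCl2[1,1'-bis(diphenylphosphino)ferrocene] cat., K3PO4, THF/H2O, 50 °C). Oxidative addition to the aryl bromide is far faster than to the primary alkyl bromide, which should therefore survive as the handle of 4.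

Further compounds
F1 | step 4 | tert-butyldimethyl(4-{10-[(trimethylsilyl)methyl]undec-10-en-1-yl}phenoxy)silane | C=C(C[Si](C)(C)C)CCCCCCCCCc1ccc(O[Si](C)(C)C(C)(C)C)cc1
F2 | step 4 | 5-(11-{4-[(tert-butyldimethylsilyl)oxy]phenyl}-2-methylideneundecyl)-5-methylfuran-2(5H)-one (racemic) | C=C(CCCCCCCCCc1ccc(O[Si](C)(C)C(C)(C)C)cc1)CC1(C)OC(=O)C=C1
F3 | step 4 | (5S)-5-[(2R)-11-{4-[(tert-butyldimethylsilyl)oxy]phenyl}-2-methyl-2-[(triethylsilyl)peroxy]undecyl]-5-methylfuran-2(5H)-one (needed isomer of the four-isomer mixture) | C[C@@](OO[Si](CC)(CC)CC)(CCCCCCCCCc1ccc(O[Si](C)(C)C(C)(C)C)cc1)C[C@]2(C)OC(=O)C=C2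
F4 | step 5 | (1R,2S)-2-phenylcyclohexyl acetate | CC(=O)O[C@@H]1CCCC[C@H]1c1ccccc1
F5 | step 5 | (1R,2S)-2-phenylcyclohexyl isopropenyl ether | C=C(C)O[C@@H]1CCCC[C@H]1c1ccccc1
F6 | step 5 | (5S)-5-[(2R)-11-{4-[(tert-butyldimethylsilyl)oxy]phenyl}-2-methyl-2-[(2-{[(1R,2S)-2-phenylcyclohexyl]oxy}propan-2-yl)peroxy]undecyl]-5-methylfuran-2(5H)-one | C[C@@](OOC(C)(C)O[C@@H]1CCCC[C@H]1c1ccccc1)(CCCCCCCCCc1ccc(O[Si](C)(C)C(C)(C)C)cc1)C[C@]2(C)OC(=O)C=C2
F7 | step 1 | 9-(8-bromooctyl)-9-borabicyclo[3.3.1]nonane | BrCCCCCCCCB1C2CCCC1CCC2
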